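The data are calculated with made-up constants, noise included.

In millimolar per minute, Wednesday's flask makes target at 0.300 mM min⁻¹ up to its first reading. Side product needs target to form, so I take this first slope, read with its scatter, as the steady use of solid substrate. The gas is held, and solid substrate is the charge that can end, the limiting reagent.

common to all: gas 0.58 mM (held)
- Wednesday's: solid substrate 2 mM; the very flask that is asked about, followed so far
- flask: solid substrate 2.0 mM; time 6.0 min

Wednesday's run (percent of the solid substrate charged)

| time / min | target / % | solid product / % |
|---|---|---|
| 0.667 | 10.0 | 0.2 |
| 1.33 | 18.7 | 0 |
| 2.00 | 26.9 | 0 |
| 2.50 | 32.9 | 0 |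
| 3.00 | 40.0 | 4.3 |

(standard deviation of a reading: 0.5 percentage points)

- in percentages every species weighs as the solid substrate in it: one side product counts as two
- for target the solid product is counted in
- as a solid, counted per litre of solution: solid substrate, solid product
- at the start none of reagent is dissolved
- what was read earlier has a scatter of 0.5 percentage points, one standard deviation
- reactions considered so far: solid product <-> target; gas <-> reagent; dissolved substrate + reagent -> target; dissolved substrate + target -> side product; 2 reagent -> homo dimer; solid substrate <-> dissolved substrate
- at the start none of the solid substrate is in solution
- dissolved substrate means what is dissolved; the solid is not counted in it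

* the target and solid product together standing at 6.0 min, as a percentage of the solid substrate charged
* concentration of dissolved substrate in solution at 6.0 min, in percent of saturation

How long does the solid substrate last? Its charge over that use gives 6.67 min, the run-out time, meaning the charge divided by the steady use. That is later than the asked 6.0 min, so I expect 90.0% of the charge used and 10.0% still there.

How much of the used part stands as target? From 2.00 min to 3.00 min Wednesday's target climbs at 0.262 mM min⁻¹, slower than the first slope, and I count the gap as side product. Holding that climb from 3.00 min on, I reckon 79.3%.

How full is the solution of dissolved substrate? The readings show the flow through it, not its level, so I put no number on it.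

The forecast gives 74%, lower than my figure, and 100%, saying the nearly straight climb suggests that “dissolved substrate is pinned at saturation by the remaining solid”.

The flask gives 73.0%, below my figure, and 0.801% of saturation.

    solid product ⇌ target, rate k1*(cs1 - [target]) while solid is left; crystals form when [target] > cs1 (solubility = 0.680 mM, k = 3.90 s⁻¹)
    gas ⇌ reagent, rate k2*(csat - [reagent]) (kL = 0.170 s⁻¹)
    dissolved substrate + reagent → target (k = 5900 M⁻¹ s⁻¹)
    dissolved substrate + target → side product (k = 730 M⁻¹ s⁻¹)
    2 reagent → homo dimer (k = 26.0 M⁻¹ s⁻¹)
    solid substrate ⇌ dissolved substrate, rate k6*(cs6 - [dissolved substrate]) while solid is left; crystals form when [dissolved substrate] > cs6 (solubility = 0.200 mM, k = 0.0270 s⁻¹)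

At 6.00 min the flask makes and uses up dissolved substrate at a ratio of 1.00, each step taken net. Solid substrate stands at 3.63% of the charge, less than the 10.0% that my run-out time left. For the neighbour flask charged with 8.0 mM, the same steady use gives a run-out time of 26.7 min, which leaves 77.5% of its charge at 6.0 min, and that flask has solid substrate standing at 75.9% of its charge at 6.00 min.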